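**Retrosynthetic overview**

- The strategy rests on ring A: the carboxyl carbon on C1 and the diaryl ether oxygen on C6 are on adjacent ring carbons, with the methoxy group on C2 next to C1. This is the pattern left when a 3-methoxy-type aryne (C1≡C6) takes up an oxygen nucleophile at C6 and CO2 at C1.
- Last disconnections: the ring B methoxymethyl ether (acid hydrolysis) and the C6′ E-enone (Heck reaction of a C6′ bromide with methyl vinyl ketone).
- Key disconnection: the C6–O ether bond and the C1–CO2H bond together, giving a ring A silylaryl triflate (already carrying the (S)-acetate), a ring B bromophenol and CO2.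
- The silylaryl triflate comes from 2-bromoresorcinol by acylation, differentiation of the two oxygens, CBS reduction to the (S)-carbinol, an O→C silyl shift, triflation and acetylation. The bromophenol comes from 2-hydroxy-4-methylbenzaldehyde by acetal protection, Baeyer–Villiger oxidation and ortho-bromination.
- No ring is formed at any stage; both benzene rings are bought.

Key step: step 12

Locants used below: ring A C1 (carboxyl-bearing) to C6 (ether-bearing); ring B C1′ (ether carbon), C2′ (OH), C4′ (CH3), C6′ (enone). The benzylic centre is S, as the target SMILES requires.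

**Route**

Step 1
Reactants: 1 2-bromoresorcinol; 2 isovaleric acid
Product: 3 1-(3-bromo-2,4-dihydroxyphenyl)-3-methylbutan-1-one
Conditions: BF3·OEt2 (solvent), 85 °C; aq. NaOAc
Reagents that add atoms: none
Why: Friedel–Crafts (Nencki-type) C-acylation, in which the two equivalent positions ortho to one hydroxyl and para to the other are the only activated sites of 1, so a single ketone should form.

Step 2
Reactants: 3 1-(3-bromo-2,4-dihydroxyphenyl)-3-methylbutan-1-one
Product: 4 1-[4-(allyloxy)-3-bromo-2-hydroxyphenyl]-3-methylbutan-1-one
Conditions: allyl bromide (1.05 equiv), K2CO3, acetone, rt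
Reagents that add atoms: allyl bromide, C=CCBr
Why: Williamson etherification, selective for the free and more acidic C4 hydroxyl because the C2 hydroxyl is held in a hydrogen bond to the ketone.

Step 3
Reactants: 4 1-[4-(allyloxy)-3-bromo-2-hydroxyphenyl]-3-methylbutan-1-one
Product: 5 1-[4-(allyloxy)-3-bromo-2-methoxyphenyl]-3-methylbutan-1-one
Conditions: MeI, K2CO3, DMF, 45 °C
Reagents that add atoms: iodomethane, CI
Why: Williamson O-methylation of the remaining chelated phenol, run far below the temperature at which an aryl allyl ether would undergo Claisen rearrangement.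

Step 4
Reactants: 5 1-[4-(allyloxy)-3-bromo-2-methoxyphenyl]-3-methylbutan-1-one
Product: 6 (S)-1-[4-(allyloxy)-3-bromo-2-methoxyphenyl]-3-methylbutan-1-ol
Conditions: (R)-1-methyl-3,3-diphenyltetrahydro-1H,3H-pyrrolo[1,2-c][1,3,2]oxazaborole (20 mol%), catecholborane, toluene, −78 → −30 °C; MeOH; 1 M NaOH wash
Reagents that add atoms: none
Why: Corey–Bakshi–Shibata reduction, in which the (R)-oxazaborolidine places the aryl group as the large and the CH2 group as the small substituent and delivers hydride to the Re face (the sense that gives (S)-1-phenylethanol from acetophenone), with catecholborane chosen because it does not hydroborate the allyl ether.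

Step 5
Reactants: 6 (S)-1-[4-(allyloxy)-3-bromo-2-methoxyphenyl]-3-methylbutan-1-ol
Product: 7 (S)-2-bromo-4-(1-hydroxy-3-methylbutyl)-3-methoxyphenol
Conditions: Pd(PPh3)4 (3 mol%), morpholine, THF, rt
Reagents that add atoms: none
Why: Tsuji–Trost-type deallylation, in which zerovalent palladium ionises the aryl allyl ether and morpholine takes the allyl group under neutral conditions, so the acid-sensitive para-hydroxybenzylic carbinol is never exposed to acid and the hindered aryl bromide should not react at room temperature.

Step 6
Reactants: 7 (S)-2-bromo-4-(1-hydroxy-3-methylbutyl)-3-methoxyphenol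
Product: 8 (S)-{2-bromo-3-methoxy-4-[3-methyl-1-(trimethylsilyloxy)butyl]phenoxy}trimethylsilane
Conditions: HMDS, Me3SiCl (cat.), THF, 60 °C; evaporate
Reagents that add atoms: hexamethyldisilazane, C[Si](C)(C)N[Si](C)(C)C
Why: O-silylation of both hydroxyls with hexamethyldisilazane, which leaves only ammonia behind so that the moisture-sensitive bis(silyl ether) can be used crude.

Step 7
Reactants: 8 (S)-{2-bromo-3-methoxy-4-[3-methyl-1-(trimethylsilyloxy)butyl]phenoxy}trimethylsilane
Product: 12 (S)-4-(1-hydroxy-3-methylbutyl)-3-methoxy-2-(trimethylsilyl)phenyl trifluoromethanesulfonate, via aryllithium 9 (not isolated), via lithium phenoxide 10 (not isolated), via silyl ether triflate 11 (not isolated)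
Conditions: n-BuLi, THF, −78 °C; PhNTf2, −78 °C → rt; 1 M HCl, THF, 0 °C
Reagents that add atoms: N-phenylbis(trifluoromethanesulfonimide), O=S(=O)(N(c1ccccc1)S(=O)(=O)C(F)(F)F)C(F)(F)F
Why: Bromine–lithium exchange followed by retro-Brook rearrangement (1,3 O→C silyl shift) places silicon on the carbon between the two oxygens and frees the phenoxide for triflation by the mild N-phenyl triflimide, after which dilute acid removes only the labile benzylic silyl ether.

Step 8
Reactants: 12 (S)-4-(1-hydroxy-3-methylbutyl)-3-methoxy-2-(trimethylsilyl)phenyl trifluoromethanesulfonate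
Product: 13 (S)-1-[2-methoxy-4-(trifluoromethylsulfonyloxy)-3-(trimethylsilyl)phenyl]-3-methylbutyl acetate
Conditions: Ac2O, pyridine, 4-(dimethylamino)pyridine (cat.), CH2Cl2, 0 °C → rt
Reagents that add atoms: acetic anhydride, CC(=O)OC(C)=O
Why: Nucleophile-catalysed O-acetylation, which reacts at the O–H bond only and so retains the S configuration.

Step 9
Reactants: 14 2-hydroxy-4-methylbenzaldehyde
Product: 15 2-(methoxymethoxy)-4-methylbenzaldehyde
Conditions: MOMCl, i-Pr2NEt, CH2Cl2, 0 °C → rt
Reagents that add atoms: chloromethyl methyl ether, COCCl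
Why: O-alkylation of the phenol with an α-chloro ether (methoxymethyl acetal formation), a standard protection of salicylaldehydes.

Step 10
Reactants: 15 2-(methoxymethoxy)-4-methylbenzaldehyde
Product: 17 2-(methoxymethoxy)-4-methylphenol, via aryl formate 16 (not isolated)
Conditions: mCPBA, CH2Cl2, 0 °C → rt; aq. Na2S2O3/NaHCO3 wash; K2CO3 (cat.), MeOH, rt
Reagents that add atoms: 3-chloroperbenzoic acid, O=C(OO)c1cccc(Cl)c1
Why: Baeyer–Villiger oxidation with migration of the electron-rich ortho-alkoxyaryl group (a Dakin-type outcome) gives the formate, which catalytic carbonate in methanol transesterifies to the phenol without touching the acetal.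

Step 11
Reactants: 17 2-(methoxymethoxy)-4-methylphenol
Product: 18 2-bromo-6-(methoxymethoxy)-4-methylphenol
Conditions: NBS, i-Pr2NH (10 mol%), CH2Cl2, 0 °C
Reagents that add atoms: N-bromosuccinimide, O=C1CCC(=O)N1Br
Why: Amine-mediated ortho-selective electrophilic bromination of a phenol, in which the para position carries the methyl group and one ortho position the acetal oxygen, leaving C6 as the only site activated by the free hydroxyl.

Step 12
Reactants: 13 (S)-1-[2-methoxy-4-(trifluoromethylsulfonyloxy)-3-(trimethylsilyl)phenyl]-3-methylbutyl acetate; 18 2-bromo-6-(methoxymethoxy)-4-methylphenol; 19 carbon dioxide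
Product: 23 3-[(S)-1-acetoxy-3-methylbutyl]-6-[2-bromo-6-(methoxymethoxy)-4-methylphenoxy]-2-methoxybenzoic acid, via potassium phenoxide 20 (not isolated), via aryne 21 (not isolated), via arylpotassium adduct 22 (not isolated)
Conditions: 18 (1.5 equiv), KH, THF, 0 °C; then KF, 18-crown-6, CO2 (1 atm), 13 added slowly, THF, 0 °C → rt; 1 M HCl to pH 3
Reagents that add atoms: none
Why: Proposed new method: fluoride attacks the trimethylsilyl group of 13 and triflate leaves to give the C1≡C6 aryne, the pre-formed proton-free potassium phenoxide adds through oxygen at C6, and the resulting C1 carbanion, flanked by the methoxy and aryloxy oxygens, is captured by dissolved CO2 to give the carboxylate. The closest known reactions are the fluoride-induced three-component coupling of arynes, amines and CO2 to anthranilic acids and the fluoride-mediated O-arylation of phenols by arynes; using an oxygen nucleophile in the three-component mode is the new element. No ring is closed and no stereocentre is created; the (S)-acetate should be a spectator because acyl transfer from an alkyl acetate to a phenoxide is uphill and fluoride in THF is not an acyl nucleophile. The selectivity needed is regiochemical: the C2 methoxy group polarises the aryne so that negative charge is best placed on the adjacent C1, and the C3 side chain pushes the methoxy methyl toward C1, so attack at the remote C6 is favoured both electronically and sterically. Carboxylation should win over protonation because the medium is aprotic (phenoxide made with KH, THF in place of acetonitrile) and because the hindered, weakly basic 2-bromo-6-alkoxyphenoxide binds CO2 only loosely and stays free to attack the aryne; the excess of phenoxide limits O-arylation of the product carboxylate.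

Step 13
Reactants: 23 3-[(S)-1-acetoxy-3-methylbutyl]-6-[2-bromo-6-(methoxymethoxy)-4-methylphenoxy]-2-methoxybenzoic acid; 24 methyl vinyl ketone
Product: 25 3-[(S)-1-acetoxy-3-methylbutyl]-2-methoxy-6-{2-(methoxymethoxy)-4-methyl-6-[(E)-3-oxobut-1-en-1-yl]phenoxy}benzoic acid
Conditions: Pd(OAc)2 (10 mol%), P(o-tol)3 (20 mol%), Et3N, 24 (4 equiv), DMF, 90 °C
Reagents that add atoms: none
Why: Mizoroki–Heck reaction, in which oxidative addition of zerovalent palladium into the aryl–bromine bond, syn carbopalladation at the terminal alkene carbon and syn β-hydride elimination should give the E-enone, the acid being carried as its triethylammonium salt.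

Step 14
Reactants: 25 3-[(S)-1-acetoxy-3-methylbutyl]-2-methoxy-6-{2-(methoxymethoxy)-4-methyl-6-[(E)-3-oxobut-1-en-1-yl]phenoxy}benzoic acid
Product: 26 3-[(S)-1-acetoxy-3-methylbutyl]-6-{2-hydroxy-4-methyl-6-[(E)-3-oxobut-1-en-1-yl]phenoxy}-2-methoxybenzoic acid (target)
Conditions: 3 M aq. HCl, THF, rt
Reagents that add atoms: none
Why: Acid-catalysed hydrolysis of the aryl methoxymethyl acetal, which is far more labile than the secondary benzylic acetate; in cold dilute aqueous acid the acetate should be neither hydrolysed nor ionised, since ring A is deactivated by the carboxyl group.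

**Compound list**

1 | 2-bromoresorcinol | Oc1cccc(O)c1Br | starting material
2 | isovaleric acid | CC(C)CC(=O)O | starting material
3 | 1-(3-bromo-2,4-dihydroxyphenyl)-3-methylbutan-1-one | CC(C)CC(=O)c1ccc(O)c(Br)c1O | intermediate
4 | 1-[4-(allyloxy)-3-bromo-2-hydroxyphenyl]-3-methylbutan-1-one | CC(C)CC(=O)c1ccc(OCC=C)c(Br)c1O | intermediate
5 | 1-[4-(allyloxy)-3-bromo-2-methoxyphenyl]-3-methylbutan-1-one | CC(C)CC(=O)c1ccc(OCC=C)c(Br)c1OC | intermediate
6 | (S)-1-[4-(allyloxy)-3-bromo-2-methoxyphenyl]-3-methylbutan-1-ol | COc1c([C@H](CC(C)C)O)ccc(OCC=C)c1Br | intermediate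
7 | (S)-2-bromo-4-(1-hydroxy-3-methylbutyl)-3-methoxyphenol | COc1c([C@H](CC(C)C)O)ccc(O)c1Br | intermediate
8 | (S)-{2-bromo-3-methoxy-4-[3-methyl-1-(trimethylsilyloxy)butyl]phenoxy}trimethylsilane | COc1c([C@H](CC(C)C)O[Si](C)(C)C)ccc(O[Si](C)(C)C)c1Br | intermediate
9 | aryllithium from bromine–lithium exchange of 8 (not isolated) | COc1c([C@H](CC(C)C)O[Si](C)(C)C)ccc(O[Si](C)(C)C)c1[Li] | intermediate
10 | lithium (S)-3-methoxy-4-[3-methyl-1-(trimethylsilyloxy)butyl]-2-(trimethylsilyl)phenoxide (not isolated) | COc1c([C@H](CC(C)C)O[Si](C)(C)C)ccc(O[Li])c1[Si](C)(C)C | intermediate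
11 | (S)-3-methoxy-4-[3-methyl-1-(trimethylsilyloxy)butyl]-2-(trimethylsilyl)phenyl trifluoromethanesulfonate (not isolated) | COc1c([C@H](CC(C)C)O[Si](C)(C)C)ccc(OS(=O)(=O)C(F)(F)F)c1[Si](C)(C)C | intermediate
12 | (S)-4-(1-hydroxy-3-methylbutyl)-3-methoxy-2-(trimethylsilyl)phenyl trifluoromethanesulfonate | COc1c([C@H](CC(C)C)O)ccc(OS(=O)(=O)C(F)(F)F)c1[Si](C)(C)C | intermediate
13 | (S)-1-[2-methoxy-4-(trifluoromethylsulfonyloxy)-3-(trimethylsilyl)phenyl]-3-methylbutyl acetate | COc1c([C@H](CC(C)C)OC(C)=O)ccc(OS(=O)(=O)C(F)(F)F)c1[Si](C)(C)C | intermediate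
14 | 2-hydroxy-4-methylbenzaldehyde | Cc1ccc(C=O)c(O)c1 | starting material
15 | 2-(methoxymethoxy)-4-methylbenzaldehyde | COCOc1cc(C)ccc1C=O | intermediate
16 | 2-(methoxymethoxy)-4-methylphenyl formate (not isolated) | COCOc1cc(C)ccc1OC=O | intermediate
17 | 2-(methoxymethoxy)-4-methylphenol | COCOc1cc(C)ccc1O | intermediate
18 | 2-bromo-6-(methoxymethoxy)-4-methylphenol | COCOc1cc(C)cc(Br)c1O | intermediate
19 | carbon dioxide | O=C=O | starting material
20 | potassium 2-bromo-6-(methoxymethoxy)-4-methylphenoxide (not isolated) | COCOc1cc(C)cc(Br)c1[O-].[K+] | intermediate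
21 | (S)-1-(2-methoxy-3,4-didehydrophenyl)-3-methylbutyl acetate, the ring A C1≡C6 aryne (not isolated) | COC1=C([C@H](CC(C)C)OC(C)=O)C=CC#C1 | intermediate
22 | arylpotassium adduct, potassium at ring A C1 and aryloxy group at C6 (not isolated) | COc1c([C@H](CC(C)C)OC(C)=O)ccc(Oc2c(OCOC)cc(C)cc2Br)c1[K] | intermediate
23 | 3-[(S)-1-acetoxy-3-methylbutyl]-6-[2-bromo-6-(methoxymethoxy)-4-methylphenoxy]-2-methoxybenzoic acid | COc1c([C@H](CC(C)C)OC(C)=O)ccc(Oc2c(OCOC)cc(C)cc2Br)c1C(=O)O | intermediate
24 | methyl vinyl ketone | C=CC(C)=O | starting material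
25 | 3-[(S)-1-acetoxy-3-methylbutyl]-2-methoxy-6-{2-(methoxymethoxy)-4-methyl-6-[(E)-3-oxobut-1-en-1-yl]phenoxy}benzoic acid | COc1c([C@H](CC(C)C)OC(C)=O)ccc(Oc2c(OCOC)cc(C)cc2/C=C/C(C)=O)c1C(=O)O | intermediate
26 | 3-[(S)-1-acetoxy-3-methylbutyl]-6-{2-hydroxy-4-methyl-6-[(E)-3-oxobut-1-en-1-yl]phenoxy}-2-methoxybenzoic acid | COc1c([C@H](CC(C)C)OC(C)=O)ccc(Oc2c(O)cc(C)cc2/C=C/C(C)=O)c1C(=O)O | target

**Step count**

Total: 14 steps. Longest linear sequence: 11 steps (steps 1–8, then 12–14).

**Steps most likely to fail**

Step 12 (Proposed new method). The C1 carbanion may be protonated before it meets CO2, giving the ether without the carboxyl group. The phenoxide may also be tied up by CO2 as an aryl carbonate that adds to the aryne through its own oxygen, and the product carboxylate may be O-arylated by a second aryne. The fallback uses known chemistry, sets out from 13 and comes back at 23. Compound 13 is treated with CsF and I2 in MeCN, so that aryne 21 inserts into the iodine–iodine bond and gives (S)-1-(3,4-diiodo-2-methoxyphenyl)-3-methylbutyl acetate F1. Iodine–magnesium exchange with i-PrMgCl·LiCl in THF at −40 °C should take place at the iodine flanked by the methoxy group and give {3-[(S)-1-acetoxy-3-methylbutyl]-6-iodo-2-methoxyphenyl}magnesium chloride F2. Quenching with CO2 and acidifying gives 3-[(S)-1-acetoxy-3-methylbutyl]-6-iodo-2-methoxybenzoic acid F3. An Ullmann ether coupling of F3 with phenol 18 (CuI, N,N-dimethylglycine, Cs2CO3, dioxane, 90 °C) then gives 23; the ortho carboxylate accelerates the coupling, and the aryl iodide should react in preference to the bromide of 18.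

Step 13. Carbopalladation at the crowded arylpalladium bromide may be slow, which leaves room for thermal polymerisation of 24, for intramolecular C–H arylation of ring A (closure to a dibenzofuran) and for decarboxylative palladation of the 2,6-dioxygenated benzoate by divalent palladium. The fallback sets out from 23 and comes back at 25: a Stille coupling of 23 with (E)-4-(tributylstannyl)but-3-en-2-one (Pd(PPh3)4, CuI, DMF, 70 °C). The E-enone arrives ready-made by transmetalation under neutral conditions and at lower temperature, with no free vinyl ketone present; no new compound F0 lies on the way.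

Step 4. Enantioselectivity may erode through uncatalysed hydride transfer from catecholborane to the slow, electron-rich, ortho-substituted ketone, or through the ortho methoxy group competing for the boron centre. The fallback sets out from 5 and comes back at 6: Noyori asymmetric transfer hydrogenation with RuCl(p-cymene)[(S,S)-N-tosyl-1,2-diphenylethylenediamine] in HCO2H/Et3N at 30–40 °C. This has no background hydride pathway, tolerates the allyl ether and the aryl bromide, and gives (S)-1-arylalkanols from aryl alkyl ketones; no new compound F0 lies on the way.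

**Further compounds**

F1 | step 12 | (S)-1-(3,4-diiodo-2-methoxyphenyl)-3-methylbutyl acetate | COc1c([C@H](CC(C)C)OC(C)=O)ccc(I)c1I
F2 | step 12 | {3-[(S)-1-acetoxy-3-methylbutyl]-6-iodo-2-methoxyphenyl}magnesium chloride | COc1c([C@H](CC(C)C)OC(C)=O)ccc(I)c1[Mg]Cl
F3 | step 12 | 3-[(S)-1-acetoxy-3-methylbutyl]-6-iodo-2-methoxybenzoic acid | COc1c([C@H](CC(C)C)OC(C)=O)ccc(I)c1C(=O)O
F0 | step 13 | none | none
F0 | step 4 | none | none
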